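## Structural features

Laxiflorin (23) is a (2S)-flavanone. Aromatic ring A is fused through C4a and C8a to the dihydropyranone ring C, and C2 of ring C carries ring B, a 4-hydroxy-3-methoxyphenyl group. Ring A has no hydrogen left: oxygen sits on C5, C7 and C8a, and carbon on C4a (the C4 carbonyl), C6 (a 2-hydroxyethyl chain) and C8 (a prenyl group). C2 is the only stereocentre, so no neighbouring centre can relay its configuration; it has to come from a reagent or catalyst. The fragile points are:

- the C2–O1 bond, which lies β to the C4 ketone and is benzylic to an electron-rich ring, so base opens ring C to the chalcone and racemises C2;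
- the prenyl alkene next to the C7 hydroxyl, which strong acid closes to a chromane and which rules out hydrogenolysis;
- any C4 carbinol on the 5,7-dioxygenated ring, which ionises readily in acid.

The real difficulty is to combine a regiodefined hexasubstituted ring A with an enantiopure C2 that survives the arrival of the C4 carbonyl. The key step uses the fact that O1 links the sp3 carbon C2 to the sp2 carbon C8a of ring A: closing ring C at O1–C8a from a C8a bromide and a C2 carbinol leaves all four bonds at C2 untouched.

## Logic of the disconnections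

**23 ⇒ 22 ⇒ 21 ⇒ 20 (no skeletal bond cut).** The three phenolic O–H bonds of 23 are traced to the acetal C–O bonds of 22, the C4 carbonyl of 22 to the carbinol of 21, and the two free hydroxyls of 21 to the Si–O bonds of 20. The reason is that a C4 ketone makes C2 epimerisable and would make any open-chain precursor prone to retro-aldol cleavage, so C4 is carried reduced and masked until ring C exists. The demand on the forward steps is that the oxidation tells the benzylic C4 carbinol from the primary alcohol, and that acid is used only once C4 is a ketone.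

**20 ⇒ 19 (O1–C8a).** This is the one bond of ring C whose formation does not involve a bond at C2. Cutting it turns the bicycle into an open 1,3-dioxygenated chain between two arenes. It demands insertion of palladium into a C–Br bond with two ortho substituents, and ring closure faster than β-hydride loss from the secondary alkoxide. A single free hydroxyl in 19 answers the question of site.

**19 ⇒ 18 (C2–H).** The stereocentre is traced to a prochiral aryl ketone. This replaces a chiral building block by a catalytic reduction. It demands catalyst control that ignores the remote C4 centre, which is therefore allowed to be a mixture.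

**18 ⇒ 13 + 15 (C3–C4 and the C4 O–Si bond).** This cut divides the molecule into a ring A half and a ring B half of similar size and uses the natural polarity of a methyl ketone and an aldehyde. It demands that the hindered aldolate be captured before it reverts; silylation in the same flask does this and means the free β-hydroxy ketone is never handled.

**13 ⇒ 11 ⇒ 7 + 8 (C4a–CHO and C8–CH2).** Both bonds lie at ring positions flanked by bromine and an acetal oxygen. In 7 these two positions are the only C–H bonds of the ring and are equivalent, so the first metalation has no regiochemical choice and the second has one site left. The demand is an amide base that does not exchange bromine, low temperature to keep the ortho-bromo aryllithium from losing LiBr, and copper to steer allylation to the primary carbon.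

**7 ⇒ 6 ⇒ 4 ⇒ 3 (O–Si, C–OH, C=C).** The C6 chain is grown from a formyl group that already sits between the two ring oxygens, by methylenation and anti-Markovnikov hydration. This fixes the position of the chain without any aromatic substitution. The demand is terminal selectivity in the hydroboration and tolerance of the aryl bromide.

**3 ⇒ 2 ⇒ 1 and 15 ⇒ 14 (O-alkyl exchange).** The methyl ethers of 1 cannot be removed at the end without also cleaving the 3'-methoxy group, so they are exchanged at the outset for methoxymethyl ethers. These direct the metalations and all leave in one mild acid step. The demand is complete double demethylation next to a formyl group.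

## Other disconnections considered

**Alternative 1:** The cut removes ring A by breaking C8–C8a and C4a–C5. Ring C remains as (S)-5-bromo-2-aryl-2,3-dihydropyran-4-one A2, and C5–C8 become the bis(trimethylsilyloxy) diene A3, derived from 3-(5-methylhex-4-enoyl)dihydrofuran-2-one.

- Forward step: a [4+2] cycloaddition would join the nucleophilic diene terminus C8 to C8a and the ketene acetal carbon C5 to the brominated carbon C4a. Loss of HBr and opening of the lactone acetal would aromatise ring A and release the hydroxyethyl chain, giving A1, one desilylation from 23.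
- In favour: it is highly convergent. The six substituents of ring A follow from the constitution of A3, with no metalation and no phenol protection on ring A. C4 arrives as the ketone.
- Against: A2 is a vinylogous ester and so a reluctant dienophile. A3 is hindered at both termini and hydrolytically labile. The new bond at C4a creates a quaternary bromide. The HBr set free meets a free C7 hydroxyl beside the prenyl group, while a base added to absorb it could open ring C and racemise C2.
- Comparison: on step economy and on the oxidation level at C4 this alternative is the better plan on paper. On the source of the C2 configuration (a catalytic asymmetric hetero-Diels–Alder reaction for A2) it is the equal of the chosen plan. On mechanism the chosen plan is safer, because each of its steps has a close analogue and C2 never sits β to a carbonyl while acid or base is generated.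

**Alternative 2:** The cut is C2–C3. The precursor is the diazoketone A5, in which C8a carries the ring B benzyl ether and C4a the diazoacetyl group.

- Forward step: a chiral dirhodium tetracarboxylate, Rh2(O2CR*)4, would form the carbenoid at C3, which inserts into the benzylic C2–H bond to give A4, closing ring C and setting C2 at once.
- In favour: one catalytic step does what the chosen plan does in two (reduction, then coupling). C4 is already a ketone. The C–H bond addressed is activated by oxygen and by an electron-rich arene.
- Against: attack of the carbenoid on the ether oxygen to give an oxonium ylide, followed by a Stevens shift of the benzyl group, is the classic competing path. The prenyl alkene and ring B offer cyclopropanation and Buchner pathways. Enantiocontrol in six-membered ketocarbenoid insertions is less dependable than in ketone transfer hydrogenation. Removing four silyl ethers from A4 with fluoride generates phenoxides on a flavanone, the very conditions that open ring C.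
- Comparison: the hexasubstituted ring A has to be built just as in the chosen plan, so on that count the two are equal. On the endgame redox count the alternative is better. On chemoselectivity and on the security of C2 the chosen plan is better.

**Alternative 3:** The cut is C4a–C5. The precursor is the lactone-capped dihydropyranone A7.

- Forward step: base would generate the dienolate across C8–C8a–C4a, whose carbon C4a attacks the lactone carbonyl C5. Ring A closes, the lactone opens to the hydroxyethyl chain, and enolisation aromatises the ring to give A6, one acetal cleavage from 23.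
- In favour: it follows the biosynthetic logic. It needs no aryl halide and no transition metal, places every ring A substituent through the chain, and ends with a single deprotection.
- Against: the most acidic site of A7 is C6–H between the C5 and C7 carbonyls, and its enolate deactivates the very carbonyl that must be attacked. Aldol and O-acylation closures compete. Base on a dihydropyranone can expel O1 from C2 by an E1cB path and racemise the stereocentre. A7 itself is a sensitive polycarbonyl compound that needs several acylation steps.
- Comparison: in protecting-group economy and nominal step count this alternative is equal or better. In control of the cyclisation mode and of C2 the chosen plan is clearly better.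

Key step: step 11

Remark: the carbinol carbon of 19 is C1 of its propanol chain, so 19 is named as a (1S)-propan-1-ol. The descriptors of 19, 20 and 23 refer to the same spatial arrangement (O > aryl > CH2 > H throughout). The C4 carbinol centre is carried as both epimers on purpose, because step 13 erases it.

## Route

Step 1
Reactants: 1 4-bromo-2,6-dimethoxybenzaldehyde
Product: 2 4-bromo-2,6-dihydroxybenzaldehyde
Conditions: BBr3 (3 equiv), CH2Cl2, −78 °C to rt; then H2O
Reagents that add atoms: none
Why: Lewis acid ether dealkylation: boron binds each ether oxygen and bromide attacks the methyl group, helped by chelation to the neighbouring formyl group. The methyl ethers are removed here because later they could not be told from the 3'-methoxy group of ring B.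

Step 2
Reactants: 2 4-bromo-2,6-dihydroxybenzaldehyde
Product: 3 4-bromo-2,6-bis(methoxymethoxy)benzaldehyde
Conditions: NaH (2.4 equiv), MOMCl (2.6 equiv), DMF, 0 °C to rt
Reagents that add atoms: chloromethyl methyl ether, COCCl
Why: Williamson-type O-alkylation of the bis-phenoxide; NaH in DMF is chosen because both hydroxyls are hydrogen-bonded to the formyl group. The acetal ethers later direct the ring metalations and leave under mild acid.

Step 3
Reactants: 3 4-bromo-2,6-bis(methoxymethoxy)benzaldehyde
Product: 4 5-bromo-2-ethenyl-1,3-bis(methoxymethoxy)benzene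
Conditions: Ph3PCH3Br, KOt-Bu, THF, 0 °C to rt
Reagents that add atoms: methyltriphenylphosphonium bromide, C[P+](c1ccccc1)(c1ccccc1)c1ccccc1.[Br-]
Why: Wittig methylenation; the unstabilised ylide adds to the hindered, non-enolisable aldehyde and does not touch the aryl bromide.

Step 4
Reactants: 4 5-bromo-2-ethenyl-1,3-bis(methoxymethoxy)benzene
Product: 6 2-[4-bromo-2,6-bis(methoxymethoxy)phenyl]ethan-1-ol, via B-(2-arylethyl)-9-borabicyclononane 5 (not isolated)
Conditions: 9-BBN, THF, 0 °C to rt; then aq. NaOH, H2O2, 0 °C to rt
Reagents that add atoms: 9-borabicyclo[3.3.1]nonane, B1C2CCCC1CCC2 (boron only in 5); hydrogen peroxide, OO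
Why: Hydroboration–oxidation; the bulky borane places boron on the terminal carbon of the styrene and alkaline peroxide exchanges C–B for C–OH, giving the anti-Markovnikov primary alcohol. Aryl bromide and acetals are inert to both reagents.

Step 5
Reactants: 6 2-[4-bromo-2,6-bis(methoxymethoxy)phenyl]ethan-1-ol
Product: 7 tert-butyl{2-[4-bromo-2,6-bis(methoxymethoxy)phenyl]ethoxy}dimethylsilane
Conditions: TBSCl, imidazole, DMF, rt
Reagents that add atoms: tert-butyldimethylsilyl chloride, CC(C)(C)[Si](C)(C)Cl
Why: Imidazole-mediated silylation of a primary alcohol; the silyl ether keeps the hydroxyl from quenching the organolithiums of steps 6, 7 and 9 and from competing in step 11.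

Step 6
Reactants: 7 tert-butyl{2-[4-bromo-2,6-bis(methoxymethoxy)phenyl]ethoxy}dimethylsilane; 8 1-bromo-3-methylbut-2-ene (prenyl bromide)
Product: 11 tert-butyl{2-[4-bromo-2,6-bis(methoxymethoxy)-3-(3-methylbut-2-en-1-yl)phenyl]ethoxy}dimethylsilane, via aryllithium 9 (not isolated), via arylcopper 10 (not isolated)
Conditions: LiN(i-Pr)2 (1.1 equiv), THF, −78 °C; CuBr·SMe2 (1.1 equiv), −78 °C; then 8, −78 to 0 °C
Reagents that add atoms: 1-bromo-3-methylbut-2-ene (compound 8), CC(C)=CCBr; LiN(i-Pr)2, [Li]N(C(C)C)C(C)C (lithium only in 9); CuBr·SMe2, Br[Cu].CSC (copper only in 10)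
Why: Directed ortho-metalation: the two ring C–H bonds of 7 are equivalent and each lies between bromine and an acetal oxygen, so the amide base gives a single aryllithium without bromine–lithium exchange. Transmetalation to monovalent copper stops loss of LiBr and directs allylic substitution to the primary carbon of 8 (SN2 mode).

Step 7
Reactants: 11 tert-butyl{2-[4-bromo-2,6-bis(methoxymethoxy)-3-(3-methylbut-2-en-1-yl)phenyl]ethoxy}dimethylsilane
Product: 13 2-bromo-5-{2-[(tert-butyldimethylsilyl)oxy]ethyl}-4,6-bis(methoxymethoxy)-3-(3-methylbut-2-en-1-yl)benzaldehyde, via aryllithium 12 (not isolated)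
Conditions: LiN(i-Pr)2 (1.2 equiv), THF, −78 °C; DMF, −78 to −40 °C; then H2O
Reagents that add atoms: N,N-dimethylformamide, CN(C)C=O; LiN(i-Pr)2, [Li]N(C(C)C)C(C)C (lithium only in 12)
Why: A second directed ortho-metalation at the only ring C–H left, again between bromine and an acetal oxygen, followed by formylation of the aryllithium with DMF. At −78 °C the coordinated ring deprotonation should be faster than removal of a prenyl CH2 proton.

Step 8
Reactants: 14 1-(4-hydroxy-3-methoxyphenyl)ethan-1-one (acetovanillone)
Product: 15 1-[3-methoxy-4-(methoxymethoxy)phenyl]ethan-1-one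
Conditions: MOMCl, i-Pr2NEt, CH2Cl2, 0 °C to rt
Reagents that add atoms: chloromethyl methyl ether, COCCl
Why: O-alkylation of the phenol; the same acetal as on ring A is used so that one acid step at the end frees all three phenols.

Step 9
Reactants: 15 1-[3-methoxy-4-(methoxymethoxy)phenyl]ethan-1-one; 13 2-bromo-5-{2-[(tert-butyldimethylsilyl)oxy]ethyl}-4,6-bis(methoxymethoxy)-3-(3-methylbut-2-en-1-yl)benzaldehyde
Product: 18 3-{2-bromo-5-[2-(tert-butyldimethylsilyloxy)ethyl]-4,6-bis(methoxymethoxy)-3-(3-methylbut-2-en-1-yl)phenyl}-3-(tert-butyldimethylsilyloxy)-1-[3-methoxy-4-(methoxymethoxy)phenyl]propan-1-one (racemic), via lithium enolate 16 (not isolated), via lithium aldolate 17 (not isolated)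
Conditions: 15, LiN(SiMe3)2, THF, −78 °C; 13, −78 °C; TBSOTf, −78 to −40 °C; aq. NaHCO3
Reagents that add atoms: tert-butyldimethylsilyl trifluoromethanesulfonate, CC(C)(C)[Si](C)(C)OS(=O)(=O)C(F)(F)F; LiN(SiMe3)2, [Li]N([Si](C)(C)C)[Si](C)(C)C (lithium only in 16 and 17)
Why: Directed aldol addition of a preformed lithium enolate to a non-enolisable aldehyde, with O-silylation of the aldolate in the same flask. Trapping at low temperature avoids handling the β-hydroxy ketone, which is open to retro-aldol cleavage and dehydration. The C4 centre is formed as a racemate because it is oxidised in step 13.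

Step 10
Reactants: 18 3-{2-bromo-5-[2-(tert-butyldimethylsilyloxy)ethyl]-4,6-bis(methoxymethoxy)-3-(3-methylbut-2-en-1-yl)phenyl}-3-(tert-butyldimethylsilyloxy)-1-[3-methoxy-4-(methoxymethoxy)phenyl]propan-1-one
Product: 19 (1S)-3-{2-bromo-5-[2-(tert-butyldimethylsilyloxy)ethyl]-4,6-bis(methoxymethoxy)-3-(3-methylbut-2-en-1-yl)phenyl}-3-(tert-butyldimethylsilyloxy)-1-[3-methoxy-4-(methoxymethoxy)phenyl]propan-1-ol (both C3 epimers)
Conditions: RuCl[(S,S)-TsDPEN](p-cymene) (2 mol %), HCO2H/Et3N (5:2), CH2Cl2, 30 °C
Reagents that add atoms: none
Why: Asymmetric transfer hydrogenation of an aryl alkyl ketone by a bifunctional ruthenium hydride–amine catalyst; the (S,S) ligand places the aryl group against the cymene ring and delivers hydride to the face that gives the (S)-carbinol, whatever the configuration of the remote silyloxy centre. Loss of CO2 makes the reduction irreversible, and the buffered medium leaves silyl ethers, acetals and the aryl bromide alone.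

Step 11
Reactants: 19 (1S)-3-{2-bromo-5-[2-(tert-butyldimethylsilyloxy)ethyl]-4,6-bis(methoxymethoxy)-3-(3-methylbut-2-en-1-yl)phenyl}-3-(tert-butyldimethylsilyloxy)-1-[3-methoxy-4-(methoxymethoxy)phenyl]propan-1-ol
Product: 20 (2S)-4-(tert-butyldimethylsilyloxy)-6-[2-(tert-butyldimethylsilyloxy)ethyl]-2-[3-methoxy-4-(methoxymethoxy)phenyl]-5,7-bis(methoxymethoxy)-8-(3-methylbut-2-en-1-yl)-3,4-dihydro-2H-chromene (both C4 epimers)
Conditions: Pd(OAc)2 (5 mol %), 2-(di-tert-butylphosphino)-1,1'-binaphthyl (6 mol %), Cs2CO3 (1.5 equiv), toluene, 80 °C
Reagents that add atoms: none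
Why: Intramolecular palladium-catalysed etherification of an aryl bromide by a secondary alcohol: zerovalent palladium, formed from Pd(OAc)2 and the bulky electron-rich phosphine, inserts into the C8a–Br bond, Cs2CO3 deprotonates the coordinated C2 hydroxyl, and C–O reductive elimination from the divalent (aryl)(alkoxo)palladium species forms O1–C8a and regenerates the catalyst. The closest known reaction type is the cyclisation of 3-(2-haloaryl)propanols bearing a secondary carbinol to chromans with di-tert-butyl biaryl phosphines, which accepts ortho-substituted halides and transfers the carbinol configuration unchanged. Ring C closes as a six-membered ring by reductive elimination from a seven-membered oxapalladacycle, and O1–C8a is the only bond made. No stereocentre is created: C2 keeps the S configuration of step 10 because none of its bonds is broken and Cs2CO3 cannot ionise the C2–H bond, and the C4 epimers pass through unchanged. The selectivity needed is reductive elimination over β-hydride elimination of the secondary alkoxide, which would reduce the C–Br bond and oxidise the carbinol; the bulk of the phosphine and the two ortho substituents on the aryl ligand both favour reductive elimination. The C2 hydroxyl is the only free hydroxyl, so no other oxygen competes, and the silyl ether at C4 closes off retro-aldol, dehydration and oxidation paths. The prenyl alkene at C8 should stay out of the reaction, since carbopalladation from C8a would have to close a four-membered ring or an endo five-membered ring.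

Step 12
Reactants: 20 (2S)-4-(tert-butyldimethylsilyloxy)-6-[2-(tert-butyldimethylsilyloxy)ethyl]-2-[3-methoxy-4-(methoxymethoxy)phenyl]-5,7-bis(methoxymethoxy)-8-(3-methylbut-2-en-1-yl)-3,4-dihydro-2H-chromene
Product: 21 (2S)-6-(2-hydroxyethyl)-2-[3-methoxy-4-(methoxymethoxy)phenyl]-5,7-bis(methoxymethoxy)-8-(3-methylbut-2-en-1-yl)-3,4-dihydro-2H-chromen-4-ol (both C4 epimers)
Conditions: Bu4NF (3 equiv), THF, 0 °C to rt
Reagents that add atoms: none
Why: Fluoride cleaves both Si–O bonds, driven by the strength of the Si–F bond. The medium is basic, which protects the acid-labile C4 carbinol on the 5,7-dioxygenated ring and the acetals, and C2 cannot epimerise because no carbonyl is present yet.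

Step 13
Reactants: 21 (2S)-6-(2-hydroxyethyl)-2-[3-methoxy-4-(methoxymethoxy)phenyl]-5,7-bis(methoxymethoxy)-8-(3-methylbut-2-en-1-yl)-3,4-dihydro-2H-chromen-4-ol
Product: 22 (2S)-6-(2-hydroxyethyl)-2-[3-methoxy-4-(methoxymethoxy)phenyl]-5,7-bis(methoxymethoxy)-8-(3-methylbut-2-en-1-yl)-2,3-dihydro-4H-chromen-4-one
Conditions: MnO2 (activated, excess), CH2Cl2, rt
Reagents that add atoms: none
Why: Chemoselective oxidation of a benzylic alcohol by MnO2, which needs activation by the adjacent arene and so leaves the saturated primary alcohol alone. Both C4 epimers converge on one ketone, and the neutral medium does not open ring C, so C2 stays S.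

Step 14
Reactants: 22 (2S)-6-(2-hydroxyethyl)-2-[3-methoxy-4-(methoxymethoxy)phenyl]-5,7-bis(methoxymethoxy)-8-(3-methylbut-2-en-1-yl)-2,3-dihydro-4H-chromen-4-one
Product: 23 laxiflorin, (2S)-5,7-dihydroxy-6-(2-hydroxyethyl)-2-(4-hydroxy-3-methoxyphenyl)-8-(3-methylbut-2-en-1-yl)-2,3-dihydro-4H-chromen-4-one
Conditions: 3 M aq. HCl, MeOH, 40 °C
Reagents that add atoms: none
Why: Acid-catalysed acetal exchange with methanol removes the three aryl methoxymethyl ethers. Dilute acid and moderate temperature are chosen so that the prenyl group does not cyclise onto the C7 hydroxyl and the C2–O1 bond does not ionise; acid meets the molecule only now that C4 is a ketone.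

## Compound list

1 | 4-bromo-2,6-dimethoxybenzaldehyde | COc1cc(Br)cc(OC)c1C=O | starting material
2 | 4-bromo-2,6-dihydroxybenzaldehyde | Oc1cc(Br)cc(O)c1C=O | intermediate
3 | 4-bromo-2,6-bis(methoxymethoxy)benzaldehyde | COCOc1cc(Br)cc(OCOC)c1C=O | intermediate
4 | 5-bromo-2-ethenyl-1,3-bis(methoxymethoxy)benzene | COCOc1cc(Br)cc(OCOC)c1C=C | intermediate
5 | 9-{2-[4-bromo-2,6-bis(methoxymethoxy)phenyl]ethyl}-9-borabicyclo[3.3.1]nonane (not isolated) | COCOc1cc(Br)cc(OCOC)c1CCB1C2CCCC1CCC2 | intermediate
6 | 2-[4-bromo-2,6-bis(methoxymethoxy)phenyl]ethan-1-ol | COCOc1cc(Br)cc(OCOC)c1CCO | intermediate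
7 | tert-butyl{2-[4-bromo-2,6-bis(methoxymethoxy)phenyl]ethoxy}dimethylsilane | COCOc1cc(Br)cc(OCOC)c1CCO[Si](C)(C)C(C)(C)C | intermediate
8 | 1-bromo-3-methylbut-2-ene (prenyl bromide) | CC(C)=CCBr | starting material
9 | aryllithium of 7, lithium at the ring carbon between Br and OCH2OMe (not isolated) | [Li]c1c(Br)cc(OCOC)c(CCO[Si](C)(C)C(C)(C)C)c1OCOC | intermediate
10 | arylcopper from 9, copper at the same carbon (not isolated) | [Cu]c1c(Br)cc(OCOC)c(CCO[Si](C)(C)C(C)(C)C)c1OCOC | intermediate
11 | tert-butyl{2-[4-bromo-2,6-bis(methoxymethoxy)-3-(3-methylbut-2-en-1-yl)phenyl]ethoxy}dimethylsilane | CC(C)=CCc1c(Br)cc(OCOC)c(CCO[Si](C)(C)C(C)(C)C)c1OCOC | intermediate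
12 | aryllithium of 11, lithium at the last ring C–H position (not isolated) | CC(C)=CCc1c(Br)c([Li])c(OCOC)c(CCO[Si](C)(C)C(C)(C)C)c1OCOC | intermediate
13 | 2-bromo-5-{2-[(tert-butyldimethylsilyl)oxy]ethyl}-4,6-bis(methoxymethoxy)-3-(3-methylbut-2-en-1-yl)benzaldehyde | CC(C)=CCc1c(Br)c(C=O)c(OCOC)c(CCO[Si](C)(C)C(C)(C)C)c1OCOC | intermediate
14 | 1-(4-hydroxy-3-methoxyphenyl)ethan-1-one (acetovanillone) | CC(=O)c1ccc(O)c(OC)c1 | starting material
15 | 1-[3-methoxy-4-(methoxymethoxy)phenyl]ethan-1-one | CC(=O)c1ccc(OCOC)c(OC)c1 | intermediate
16 | lithium enolate of 15 (not isolated) | C=C(O[Li])c1ccc(OCOC)c(OC)c1 | intermediate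
17 | lithium aldolate from 16 and 13, racemic (not isolated) | COCOc1ccc(C(=O)CC(O[Li])c2c(Br)c(CC=C(C)C)c(OCOC)c(CCO[Si](C)(C)C(C)(C)C)c2OCOC)cc1OC | intermediate
18 | 3-{2-bromo-5-[2-(tert-butyldimethylsilyloxy)ethyl]-4,6-bis(methoxymethoxy)-3-(3-methylbut-2-en-1-yl)phenyl}-3-(tert-butyldimethylsilyloxy)-1-[3-methoxy-4-(methoxymethoxy)phenyl]propan-1-one, racemic | COCOc1ccc(C(=O)CC(O[Si](C)(C)C(C)(C)C)c2c(Br)c(CC=C(C)C)c(OCOC)c(CCO[Si](C)(C)C(C)(C)C)c2OCOC)cc1OC | intermediate
19 | (1S)-3-{2-bromo-5-[2-(tert-butyldimethylsilyloxy)ethyl]-4,6-bis(methoxymethoxy)-3-(3-methylbut-2-en-1-yl)phenyl}-3-(tert-butyldimethylsilyloxy)-1-[3-methoxy-4-(methoxymethoxy)phenyl]propan-1-ol, both C3 epimers | COCOc1ccc([C@@H](O)CC(O[Si](C)(C)C(C)(C)C)c2c(Br)c(CC=C(C)C)c(OCOC)c(CCO[Si](C)(C)C(C)(C)C)c2OCOC)cc1OC | intermediate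
20 | (2S)-4-(tert-butyldimethylsilyloxy)-6-[2-(tert-butyldimethylsilyloxy)ethyl]-2-[3-methoxy-4-(methoxymethoxy)phenyl]-5,7-bis(methoxymethoxy)-8-(3-methylbut-2-en-1-yl)-3,4-dihydro-2H-chromene, both C4 epimers | COCOc1ccc([C@@H]2CC(O[Si](C)(C)C(C)(C)C)c3c(OCOC)c(CCO[Si](C)(C)C(C)(C)C)c(OCOC)c(CC=C(C)C)c3O2)cc1OC | intermediate
21 | (2S)-6-(2-hydroxyethyl)-2-[3-methoxy-4-(methoxymethoxy)phenyl]-5,7-bis(methoxymethoxy)-8-(3-methylbut-2-en-1-yl)-3,4-dihydro-2H-chromen-4-ol, both C4 epimers | COCOc1ccc([C@@H]2CC(O)c3c(OCOC)c(CCO)c(OCOC)c(CC=C(C)C)c3O2)cc1OC | intermediate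
22 | (2S)-6-(2-hydroxyethyl)-2-[3-methoxy-4-(methoxymethoxy)phenyl]-5,7-bis(methoxymethoxy)-8-(3-methylbut-2-en-1-yl)-2,3-dihydro-4H-chromen-4-one | COCOc1ccc([C@@H]2CC(=O)c3c(OCOC)c(CCO)c(OCOC)c(CC=C(C)C)c3O2)cc1OC | intermediate
23 | laxiflorin, (2S)-5,7-dihydroxy-6-(2-hydroxyethyl)-2-(4-hydroxy-3-methoxyphenyl)-8-(3-methylbut-2-en-1-yl)-2,3-dihydro-4H-chromen-4-one | COc1cc([C@@H]2CC(=O)c3c(O)c(CCO)c(O)c(CC=C(C)C)c3O2)ccc1O | target

## Step count and least certain steps

Total: 14 steps. Longest linear sequence: 13 steps (steps 1–7 and 9–14, from 1 to 23); step 8 prepares 15 on the side.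

**Step 11 (key step).** The most likely failure is slow insertion of palladium into the C–Br bond, which has substituents on both ortho carbons, so that β-hydride elimination from the alkoxide and reduction of the C–Br bond overtake ring closure. The fallback forms the other ether bond, C2–O1, with inversion, and needs no palladium.
- It sets out from 18, which is reduced with RuCl[(R,R)-TsDPEN](p-cymene) and HCO2H/Et3N to the (1R)-carbinol F1.
- F1 is deprotonated with n-BuLi and treated with t-BuLi at −78 °C (bromine–lithium exchange), then at once with B(OMe)3 and afterwards with NaOH/H2O2. This turns C8a–Br into C8a–OH and gives the (1R)-phenol F2. Immediate borylation is needed so that the silyl group does not migrate from oxygen to the lithiated carbon.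
- Mitsunobu cyclisation of F2 (PPh3, diisopropyl azodicarboxylate, THF, 0 °C) closes ring C with inversion at C2 and comes back to the route at 20.

**Step 6.** Two processes threaten it: loss of LiBr from the ortho-bromo aryllithium if the mixture warms before transmetalation, and attack at the tertiary end of the allyl system (SN2' mode), which would give the 1,1-dimethylallyl isomer. The fallback sets out from 7 and uses the same metalation and copper transmetalation, but alkylates with allyl bromide, which has no such regiochemical choice, to give the allyl arene F3. Cross-metathesis of F3 with 2-methylbut-2-ene (second-generation Grubbs catalyst, CH2Cl2, 40 °C) comes back at 11.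

**Step 7.** The risk is deprotonation of the benzylic and allylic CH2 of the prenyl group in competition with ring metalation, besides loss of LiBr. The fallback reverses the order of the two ring substitutions.
- It sets out from 7, which is metalated with LiN(i-Pr)2 and formylated with DMF to the aldehyde F4.
- F4 is masked in the flask as the lithium α-amino alkoxide F5 by addition of LiN(Me)CH2CH2NMe2.
- The last ring C–H is then metalated with LiN(i-Pr)2, transmetalated with CuBr·SMe2 and alkylated with 8; aqueous work-up releases the formyl group and comes back at 13.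

**Step 9.** The risk is retro-aldol cleavage of the hindered aldolate 17 before silylation is complete, and enol silylation of the product by excess triflate. The fallback separates addition and protection and uses a covalent boron aldolate that does not revert.
- It sets out from 15, which is enolised with (c-C6H11)2BCl/Et3N (Et2O, 0 °C) to the boron enolate F6.
- 13 is added at −78 °C, and work-up with H2O2 in pH 7 buffer/MeOH gives the free aldol F7.
- F7 is silylated with TBSOTf/2,6-lutidine (CH2Cl2, −78 °C) and comes back at 18.

**Step 13.** The risk is sluggish oxidation, because the neighbouring C5 acetal pushes the C4–H bond towards the plane of ring A where it overlaps poorly with the arene; long exposure would then erode chemoselectivity. The fallback removes the need for selectivity.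
- It sets out from 21, whose primary hydroxyl alone is silylated (TBSCl, imidazole, CH2Cl2, −20 °C) to the monosilyl ether F8.
- Dess–Martin periodinane with NaHCO3 oxidises the only free hydroxyl to the silylated flavanone F9.
- 3 M aq. HCl in MeOH removes the silyl ether together with the three acetals and comes back at 23.

## Further compounds

F1 | step 11 | (1R)-3-{2-bromo-5-[2-(tert-butyldimethylsilyloxy)ethyl]-4,6-bis(methoxymethoxy)-3-(3-methylbut-2-en-1-yl)phenyl}-3-(tert-butyldimethylsilyloxy)-1-[3-methoxy-4-(methoxymethoxy)phenyl]propan-1-ol, both C3 epimers | COCOc1ccc([C@H](O)CC(O[Si](C)(C)C(C)(C)C)c2c(Br)c(CC=C(C)C)c(OCOC)c(CCO[Si](C)(C)C(C)(C)C)c2OCOC)cc1OC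
F2 | step 11 | (1R)-3-{5-[2-(tert-butyldimethylsilyloxy)ethyl]-2-hydroxy-4,6-bis(methoxymethoxy)-3-(3-methylbut-2-en-1-yl)phenyl}-3-(tert-butyldimethylsilyloxy)-1-[3-methoxy-4-(methoxymethoxy)phenyl]propan-1-ol, both C3 epimers | COCOc1ccc([C@H](O)CC(O[Si](C)(C)C(C)(C)C)c2c(O)c(CC=C(C)C)c(OCOC)c(CCO[Si](C)(C)C(C)(C)C)c2OCOC)cc1OC
F3 | step 6 | tert-butyl{2-[4-bromo-2,6-bis(methoxymethoxy)-3-(prop-2-en-1-yl)phenyl]ethoxy}dimethylsilane | C=CCc1c(Br)cc(OCOC)c(CCO[Si](C)(C)C(C)(C)C)c1OCOC
F4 | step 7 | 2-bromo-5-{2-[(tert-butyldimethylsilyl)oxy]ethyl}-4,6-bis(methoxymethoxy)benzaldehyde | O=Cc1c(Br)cc(OCOC)c(CCO[Si](C)(C)C(C)(C)C)c1OCOC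
F5 | step 7 | lithium α-amino alkoxide from F4 and lithium N,N,N'-trimethylethylenediamide (not isolated) | CN(C)CCN(C)C(O[Li])c1c(Br)cc(OCOC)c(CCO[Si](C)(C)C(C)(C)C)c1OCOC
F6 | step 9 | dicyclohexylboron enolate of 15 (not isolated) | C=C(OB(C1CCCCC1)C1CCCCC1)c1ccc(OCOC)c(OC)c1
F7 | step 9 | 3-{2-bromo-5-[2-(tert-butyldimethylsilyloxy)ethyl]-4,6-bis(methoxymethoxy)-3-(3-methylbut-2-en-1-yl)phenyl}-3-hydroxy-1-[3-methoxy-4-(methoxymethoxy)phenyl]propan-1-one, racemic | COCOc1ccc(C(=O)CC(O)c2c(Br)c(CC=C(C)C)c(OCOC)c(CCO[Si](C)(C)C(C)(C)C)c2OCOC)cc1OC
F8 | step 13 | (2S)-6-[2-(tert-butyldimethylsilyloxy)ethyl]-2-[3-methoxy-4-(methoxymethoxy)phenyl]-5,7-bis(methoxymethoxy)-8-(3-methylbut-2-en-1-yl)-3,4-dihydro-2H-chromen-4-ol, both C4 epimers | COCOc1ccc([C@@H]2CC(O)c3c(OCOC)c(CCO[Si](C)(C)C(C)(C)C)c(OCOC)c(CC=C(C)C)c3O2)cc1OC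
F9 | step 13 | (2S)-6-[2-(tert-butyldimethylsilyloxy)ethyl]-2-[3-methoxy-4-(methoxymethoxy)phenyl]-5,7-bis(methoxymethoxy)-8-(3-methylbut-2-en-1-yl)-2,3-dihydro-4H-chromen-4-one | COCOc1ccc([C@@H]2CC(=O)c3c(OCOC)c(CCO[Si](C)(C)C(C)(C)C)c(OCOC)c(CC=C(C)C)c3O2)cc1OC
A1 | alternative 1 | 4'-O-(tert-butyldimethylsilyl)laxiflorin | CC(C)(C)[Si](C)(C)Oc1ccc([C@@H]2CC(=O)c3c(O)c(CCO)c(O)c(CC=C(C)C)c3O2)cc1OC
A2 | alternative 1 | (2S)-5-bromo-2-[4-(tert-butyldimethylsilyloxy)-3-methoxyphenyl]-2,3-dihydro-4H-pyran-4-one | COc1cc([C@@H]2CC(=O)C(Br)=CO2)ccc1O[Si](C)(C)C(C)(C)C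
A3 | alternative 1 | 5-(trimethylsilyloxy)-4-[5-methyl-1-(trimethylsilyloxy)hexa-1,4-dien-1-yl]-2,3-dihydrofuran | CC(C)=CCC=C(O[Si](C)(C)C)C1=C(O[Si](C)(C)C)OCC1
A4 | alternative 2 | (2S)-tetrakis(tert-butyldimethylsilyl)laxiflorin | CC(C)(C)[Si](C)(C)Oc1ccc([C@@H]2CC(=O)c3c(O[Si](C)(C)C(C)(C)C)c(CCO[Si](C)(C)C(C)(C)C)c(O[Si](C)(C)C(C)(C)C)c(CC=C(C)C)c3O2)cc1OC
A5 | alternative 2 | 2-diazo-1-{2-[4-(tert-butyldimethylsilyloxy)-3-methoxybenzyloxy]-4,6-bis(tert-butyldimethylsilyloxy)-5-[2-(tert-butyldimethylsilyloxy)ethyl]-3-(3-methylbut-2-en-1-yl)phenyl}ethan-1-one | [N-]=[N+]=CC(=O)c1c(OCc2ccc(O[Si](C)(C)C(C)(C)C)c(OC)c2)c(CC=C(C)C)c(O[Si](C)(C)C(C)(C)C)c(CCO[Si](C)(C)C(C)(C)C)c1O[Si](C)(C)C(C)(C)C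
A6 | alternative 3 | 4'-O-(methoxymethyl)laxiflorin | COCOc1ccc([C@@H]2CC(=O)c3c(O)c(CCO)c(O)c(CC=C(C)C)c3O2)cc1OC
A7 | alternative 3 | (2S)-2-[3-methoxy-4-(methoxymethoxy)phenyl]-6-[5-methyl-1-oxo-1-(2-oxotetrahydrofuran-3-yl)hex-4-en-2-yl]-2,3-dihydro-4H-pyran-4-one, side-chain centres unspecified | COCOc1ccc([C@@H]2CC(=O)C=C(C(CC=C(C)C)C(=O)C3CCOC3=O)O2)cc1OC
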